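**Retrosynthetic overview**

1. Target 15 is the 3,4-trans (3R,4R) α,β-dibenzyl-γ-butyrolactone; the phenol is carried as a benzyl ether (14) and freed in the last step.
2. Key disconnection, one operation: the lactone C2(=O)–C3 bond and the exocyclic C3–CH2/aryl bond are cut together, giving the acyclic homoallylic oxalate 11 and aryl bromide 12. The only ring, the γ-lactone, is formed here.
3. Enabling feature: carbonyl C2 sits on ring O1, which is tied through C5 and C4 to C3, and C3 carries an exocyclic benzylic CH2. C2 can therefore be an O1-bound alkoxycarbonyl radical and C3/CH2 a vinyl group; 5-exo closure leaves the radical on the carbon that must receive the guaiacyl ring, and the adjacent C4 stereocentre directs trans.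
4. Alcohol 8, holding the single pre-set stereocentre (C4), comes from Evans deconjugative alkylation of N-crotonyl imide 4 with bromide 5, then LiBH4 cleavage; oxalyl chloride 9 supplies C2.

Key step: step 5

Remark: the two stereocentres are read as (3R,4R), i.e. 3,4-trans; compounds 5, 9 and 12 are taken as catalogue chemicals.

**Route**

Step 1
Reactants: 1 (R)-4-benzyloxazolidin-2-one; 2 (E)-but-2-enoyl chloride
Product: 4 (R)-4-benzyl-3-[(E)-but-2-enoyl]oxazolidin-2-one, via N-lithio oxazolidinone 3 (not isolated)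
Conditions: n-BuLi, THF, −78 °C; then 2, −78 → 0 °C
Reagents that add atoms: none
Why: N-acylation of the lithiated Evans oxazolidinone by the acid chloride is fast at low temperature, and the absence of an amine base avoids vinylketene formation from the crotonyl chloride; no stereocentre is made.

Step 2
Reactants: 4 (R)-4-benzyl-3-[(E)-but-2-enoyl]oxazolidin-2-one; 5 3,4,5-trimethoxybenzyl bromide
Product: 7 (R)-4-benzyl-3-[(2R)-2-(3,4,5-trimethoxybenzyl)but-3-enoyl]oxazolidin-2-one, via sodium (Z)-dienolate 6 (not isolated)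
Conditions: NaHMDS, THF, −78 °C; then 5, −78 → −40 °C; cold NH4Cl quench
Reagents that add atoms: none
Why: Evans asymmetric alkylation in its deconjugative form: γ-deprotonation gives the sodium-chelated (Z)-dienolate, which should react with the benzylic bromide at the α-carbon on the face opposite the C4 benzyl group of the (R)-auxiliary, setting the new centre as (R) and moving the double bond to the terminal vinyl position.

Step 3
Reactants: 7 (R)-4-benzyl-3-[(2R)-2-(3,4,5-trimethoxybenzyl)but-3-enoyl]oxazolidin-2-one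
Product: 8 (2R)-2-(3,4,5-trimethoxybenzyl)but-3-en-1-ol
Conditions: LiBH4, THF, 0 °C → rt; aq. NH4Cl
Reagents that add atoms: none
Why: Reductive cleavage of the N-acyloxazolidinone: hydride attacks the exocyclic carbonyl, the weakly basic conditions should leave the α-stereocentre and the β,γ-alkene in place, and the auxiliary is released for recovery.

Step 4
Reactants: 8 (2R)-2-(3,4,5-trimethoxybenzyl)but-3-en-1-ol; 9 oxalyl chloride
Product: 11 (2R)-2-(3,4,5-trimethoxybenzyl)but-3-en-1-yl hydrogen oxalate, via alkyl chlorooxoacetate 10 (not isolated)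
Conditions: 9 (excess), Et2O, 0 °C → rt; evaporate; then H2O, THF, 0 °C
Reagents that add atoms: water, O
Why: Acylation of a primary alcohol by excess oxalyl chloride should stop at the mono-ester acid chloride, and water then hydrolyses the remaining acyl chloride much faster than the ester, the standard preparation of alkyl hydrogen oxalates.

Step 5
Reactants: 11 (2R)-2-(3,4,5-trimethoxybenzyl)but-3-en-1-yl hydrogen oxalate; 12 1-(benzyloxy)-4-bromo-2-methoxybenzene
Product: 14 (3R,4R)-3-[4-(benzyloxy)-3-methoxybenzyl]-4-(3,4,5-trimethoxybenzyl)dihydrofuran-2(3H)-one, via cesium oxalate 13 (not isolated)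
Conditions: Ir[dF(CF3)ppy]2(dtbbpy)PF6 (1 mol %), NiBr2·dme (10 mol %), dtbbpy (15 mol %), CsHCO3 (1.1 equiv), 12 (1.5 equiv), DME/DMF, degassed, blue LEDs, rt
Reagents that add atoms: none
Why: Alkoxycarbonyl radical cyclization–cross-coupling cascade under Ni/photoredox dual catalysis: the excited Ir(III) complex oxidizes the oxalate carboxylate of 13, loss of one CO2 leaves a primary alkoxycarbonyl radical (slow to lose the second CO2), this adds to the internal vinyl carbon to form the lactone C2–C3 bond, and the exocyclic primary radical is captured by the (dtbbpy)Ni(aryl)Br complex from oxidative addition of 12 and reductively eliminated as the CH2–aryl bond, Ir(II) returning Ni(I) to Ni(0). The closest known reaction type is the Ni/photoredox alkoxycarbonyl radical cyclization–arylation of homoallylic oxalate salts with aryl bromides, backed by the older tin-mediated 5-exo cyclizations of homoallylic selenocarbonates to γ-butyrolactones. The γ-lactone closes in the 5-exo-trig mode. The new C3 stereocentre is controlled by the existing C4 centre: in the chair-like Beckwith–Houk transition state the trimethoxybenzyl group lies pseudo-equatorial, so the new exocyclic arm should end up trans to it, which is also the thermodynamically preferred 3,4-trans lactone. The step needs ring closure to outrun nickel capture of the acyl radical and 5-exo to beat 6-endo attack; the short O1–C5–C4 tether, the unhindered terminal vinyl acceptor and the unimolecular closure secure both, and the exocyclic radical has no faster intramolecular outlet than capture by nickel.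

Step 6
Reactants: 14 (3R,4R)-3-[4-(benzyloxy)-3-methoxybenzyl]-4-(3,4,5-trimethoxybenzyl)dihydrofuran-2(3H)-one
Product: 15 (3R,4R)-3-(4-hydroxy-3-methoxybenzyl)-4-(3,4,5-trimethoxybenzyl)dihydrofuran-2(3H)-one
Conditions: H2 (1 atm), 10% Pd/C, EtOAc/EtOH, rt
Reagents that add atoms: none
Why: Catalytic hydrogenolysis of the benzyl aryl ether should be selective beside the lactone and the aryl methyl ethers, no alkene remains, and the neutral conditions leave C3 and C4 untouched.

**Compound list**

1 | (R)-4-benzyloxazolidin-2-one | O=C1N[C@H](Cc2ccccc2)CO1 | starting material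
2 | (E)-but-2-enoyl chloride | C/C=C/C(Cl)=O | starting material
3 | lithium salt of (R)-4-benzyloxazolidin-2-one (N-lithio oxazolidinone) | [Li+].O=C1[N-][C@H](Cc2ccccc2)CO1 | intermediate
4 | (R)-4-benzyl-3-[(E)-but-2-enoyl]oxazolidin-2-one | C/C=C/C(=O)N1[C@H](Cc2ccccc2)COC1=O | intermediate
5 | 3,4,5-trimethoxybenzyl bromide | COc1cc(CBr)cc(OC)c1OC | starting material
6 | sodium (Z)-1-[(R)-4-benzyl-2-oxooxazolidin-3-yl]buta-1,3-dien-1-olate | [Na+].[O-]/C(=C\C=C)N1[C@H](Cc2ccccc2)COC1=O | intermediate
7 | (R)-4-benzyl-3-[(2R)-2-(3,4,5-trimethoxybenzyl)but-3-enoyl]oxazolidin-2-one | C=C[C@@H](Cc1cc(OC)c(OC)c(OC)c1)C(=O)N1[C@H](Cc2ccccc2)COC1=O | intermediate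
8 | (2R)-2-(3,4,5-trimethoxybenzyl)but-3-en-1-ol | OC[C@@H](C=C)Cc1cc(OC)c(OC)c(OC)c1 | intermediate
9 | oxalyl chloride | O=C(Cl)C(Cl)=O | starting material
10 | (2R)-2-(3,4,5-trimethoxybenzyl)but-3-en-1-yl 2-chloro-2-oxoacetate | O=C(Cl)C(=O)OC[C@@H](C=C)Cc1cc(OC)c(OC)c(OC)c1 | intermediate
11 | (2R)-2-(3,4,5-trimethoxybenzyl)but-3-en-1-yl hydrogen oxalate | OC(=O)C(=O)OC[C@@H](C=C)Cc1cc(OC)c(OC)c(OC)c1 | intermediate
12 | 1-(benzyloxy)-4-bromo-2-methoxybenzene | COc1cc(Br)ccc1OCc1ccccc1 | starting material
13 | cesium (2R)-2-(3,4,5-trimethoxybenzyl)but-3-en-1-yl oxalate | [Cs+].[O-]C(=O)C(=O)OC[C@@H](C=C)Cc1cc(OC)c(OC)c(OC)c1 | intermediate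
14 | (3R,4R)-3-[4-(benzyloxy)-3-methoxybenzyl]-4-(3,4,5-trimethoxybenzyl)dihydrofuran-2(3H)-one | COc1cc(C[C@H]2C(=O)OC[C@@H]2Cc2cc(OC)c(OC)c(OC)c2)ccc1OCc1ccccc1 | intermediate
15 | (3R,4R)-3-(4-hydroxy-3-methoxybenzyl)-4-(3,4,5-trimethoxybenzyl)dihydrofuran-2(3H)-one | COc1cc(C[C@H]2C(=O)OC[C@@H]2Cc2cc(OC)c(OC)c(OC)c2)ccc1O | target

**Step count and risks**

Total steps: 6. Longest linear sequence: 6 (steps 1–6; 5, 9 and 12 enter as purchased materials).

Steps most likely to fail:

Step 5. The alkoxycarbonyl radical may be intercepted by nickel before ring closure, oxidative addition of the electron-rich aryl bromide may be slow, and the alkylnickel intermediate may undergo β-hydride elimination. The fallback sets out from 8 and comes back at 14; it puts the aryl group on the alkene first and then closes the ring through the same C2–C3 bond in a tin-mediated radical cyclization. Wittig methylenation of 4-(benzyloxy)-3-methoxybenzaldehyde (Ph3PCH3Br, KOt-Bu, THF) should give 1-(benzyloxy)-4-ethenyl-2-methoxybenzene F1. Cross-metathesis of 8 with excess F1 (Hoveyda–Grubbs II, CH2Cl2, 40 °C) should give (2R,3E)-4-[4-(benzyloxy)-3-methoxyphenyl]-2-(3,4,5-trimethoxybenzyl)but-3-en-1-ol F2. Phosgene (toluene solution) and pyridine at 0 °C convert it into the carbonochloridate (chloroformate) of that alcohol F3, and benzeneselenol with pyridine into the corresponding O-alkyl Se-phenyl carbonoselenoate F4. Slow addition of Bu3SnH/AIBN in benzene at 80 °C should then generate the alkoxycarbonyl radical, which closes 5-exo onto the styrene; the benzylic radical is reduced by the stannane to give 14. Should the trans preference at C3 be incomplete in either variant, C3 is the only base-labile centre and equilibration with DBU converges on the 3,4-trans lactone.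

Step 2. The dienolate may alkylate at the γ- instead of the α-carbon, and base may move the double bond back into conjugation after alkylation, with loss of the new stereocentre. The fallback sets out from 1 and comes back at 8; it uses an ordinary saturated enolate and unmasks the vinyl group afterwards by selenoxide elimination. γ-Butyrolactone is opened with sodium benzeneselenolate (PhSeSePh, NaBH4, DMF, 120 °C) to 4-(phenylselanyl)butanoic acid F5. Pivaloyl chloride and Et3N (THF, −20 °C) give 4-(phenylselanyl)butanoic pivalic anhydride F6, which acylates the N-lithio oxazolidinone 3 made from 1 to give (R)-4-benzyl-3-[4-(phenylselanyl)butanoyl]oxazolidin-2-one F7. NaHMDS (THF, −78 °C) forms sodium (Z)-1-[(R)-4-benzyl-2-oxooxazolidin-3-yl]-4-(phenylselanyl)but-1-en-1-olate F8, which should be alkylated by 5 anti to the auxiliary benzyl group to give (R)-4-benzyl-3-[(2R)-4-(phenylselanyl)-2-(3,4,5-trimethoxybenzyl)butanoyl]oxazolidin-2-one F9. LiBH4 (THF, 0 °C) gives (2R)-4-(phenylselanyl)-2-(3,4,5-trimethoxybenzyl)butan-1-ol F10. H2O2 with pyridine (CH2Cl2, 0 °C → rt) oxidizes it to (2R)-4-(phenylseleninyl)-2-(3,4,5-trimethoxybenzyl)butan-1-ol F11, which should undergo syn-elimination at rt to 8.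

Step 4. Double acylation may give the symmetrical dialkyl oxalate, and the half-ester may be hydrolysed during aqueous work-up. The fallback sets out from 8 and comes back at 11; it differentiates the two oxalate termini with an acid-labile ester instead of relying on excess reagent. tert-Butyl chlorooxoacetate with pyridine (CH2Cl2, 0 °C) should give tert-butyl (2R)-2-(3,4,5-trimethoxybenzyl)but-3-en-1-yl oxalate F12, and TFA/CH2Cl2 at 0 °C should cleave only the tert-butyl ester to give 11 without aqueous base.

**Further compounds**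

F1 | step 5 | 1-(benzyloxy)-4-ethenyl-2-methoxybenzene | C=Cc1ccc(OCc2ccccc2)c(OC)c1
F2 | step 5 | (2R,3E)-4-[4-(benzyloxy)-3-methoxyphenyl]-2-(3,4,5-trimethoxybenzyl)but-3-en-1-ol | OC[C@@H](/C=C/c1ccc(OCc2ccccc2)c(OC)c1)Cc1cc(OC)c(OC)c(OC)c1
F3 | step 5 | (2R,3E)-4-[4-(benzyloxy)-3-methoxyphenyl]-2-(3,4,5-trimethoxybenzyl)but-3-en-1-yl carbonochloridate | O=C(Cl)OC[C@@H](/C=C/c1ccc(OCc2ccccc2)c(OC)c1)Cc1cc(OC)c(OC)c(OC)c1
F4 | step 5 | O-[(2R,3E)-4-[4-(benzyloxy)-3-methoxyphenyl]-2-(3,4,5-trimethoxybenzyl)but-3-en-1-yl] Se-phenyl carbonoselenoate | O=C([Se]c1ccccc1)OC[C@@H](/C=C/c1ccc(OCc2ccccc2)c(OC)c1)Cc1cc(OC)c(OC)c(OC)c1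
F5 | step 2 | 4-(phenylselanyl)butanoic acid | OC(=O)CCC[Se]c1ccccc1
F6 | step 2 | 4-(phenylselanyl)butanoic pivalic anhydride | CC(C)(C)C(=O)OC(=O)CCC[Se]c1ccccc1
F7 | step 2 | (R)-4-benzyl-3-[4-(phenylselanyl)butanoyl]oxazolidin-2-one | O=C(CCC[Se]c1ccccc1)N1[C@H](Cc2ccccc2)COC1=O
F8 | step 2 | sodium (Z)-1-[(R)-4-benzyl-2-oxooxazolidin-3-yl]-4-(phenylselanyl)but-1-en-1-olate | [Na+].[O-]/C(=C\CC[Se]c1ccccc1)N1[C@H](Cc2ccccc2)COC1=O
F9 | step 2 | (R)-4-benzyl-3-[(2R)-4-(phenylselanyl)-2-(3,4,5-trimethoxybenzyl)butanoyl]oxazolidin-2-one | [Se](c1ccccc1)CC[C@@H](Cc2cc(OC)c(OC)c(OC)c2)C(=O)N3[C@H](Cc4ccccc4)COC3=O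
F10 | step 2 | (2R)-4-(phenylselanyl)-2-(3,4,5-trimethoxybenzyl)butan-1-ol | OC[C@@H](CC[Se]c1ccccc1)Cc1cc(OC)c(OC)c(OC)c1
F11 | step 2 | (2R)-4-(phenylseleninyl)-2-(3,4,5-trimethoxybenzyl)butan-1-ol | OC[C@@H](CC[Se](=O)c1ccccc1)Cc1cc(OC)c(OC)c(OC)c1
F12 | step 4 | tert-butyl (2R)-2-(3,4,5-trimethoxybenzyl)but-3-en-1-yl oxalate | CC(C)(C)OC(=O)C(=O)OC[C@@H](C=C)Cc1cc(OC)c(OC)c(OC)c1
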